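# Proposed synthesis of methyl 8β-acetoxy-3β-(isobutyryloxy)eudesma-4,11(13)-dien-12-oate (CNP0127901.1)

Conventions: eudesmane numbering is used throughout (ring A = C1, C2, C3, C4, C5, C10; ring B = C5 to C10; methyls on C4 and C10; C11 on C7 carries the ester carbon C12 and the methylene C13). β means the face of the C10 methyl group. TBS = tert-butyldimethylsilyl. The target is (3S,7R,8R,10R).

## Analysis of the target

The target is a bicyclic eudesmane: two fused six-membered carbocycles sharing C5–C10, with a tetrasubstituted C4=C5 alkene at the ring fusion. It has four stereocentres: the all-carbon quaternary C10, the isobutyrate carbon C3, the acetate carbon C8 and the acrylate-bearing C7. The C10 methyl, O3, O8 and the C7 side chain all lie on the β face. The C7 side chain is equatorial and cis to the axial 8β-oxygen, which is 1,3-diaxial to the C10 methyl. C3 is allylic and 1,4 to C10 across ring A. The sensitive groups are the α-substituted acrylate (a Michael acceptor that also relactonises onto a free 8-hydroxyl), two different esters on secondary alcohols that must be told apart, and the ionisable allylic C3–O bond. The hard part is the quaternary C10, which is remote from every heteroatom and must be set in absolute terms; C3, C7 and C8 can then be relayed from it. The strategy rests on reading ring A as a hidden 2,4-dimethylphenol: O3 is ortho to the C4 methyl and para to the methyl-bearing C10, and the meta carbon C5 carries the chain C6–C9. An electrophile at C9 tethered through C5 can therefore dearomatise the ring at C10, and the C8 oxygen is the carbonyl of a diazoketone.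

## Retrosynthetic reasoning

**Acyl–oxygen bonds at O3 and O8.** Target 32 is the isobutyrate of alcohol 31, which is the desilylated form of 30, the acetate of hydroxy ester 29. Cutting the two acyl groups last, in this order, lets the two secondary oxygens be distinguished by a silyl ether placed on O3 much earlier. The forward steps are acylations that break no bond at a stereocentre.

**C12–O8 bond (the lactone).** Hydroxy ester 29 is traced through carboxylate 28 to the cis-fused α-methylene lactone 27. The lactone ties C7 and C8 together, hides the 8-hydroxyl during the methylenation, and is what reduction of a 7-(carboxymethyl) 8-ketone gives anyway. The forward step must open a γ-lactone against its ring-closing equilibrium and without conjugate addition to C13. An alkoxide in alcohol cannot do this, so the opening is done irreversibly with hydroxide and the carboxylate is then O-methylated.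

**C11=C13 bond.** Methylene lactone 27 is cut to amine 25 and then to lactone 24. On the lactone, C11 is the only acidic position, so the one-carbon unit can be added as an aminomethyl group and eliminated.

**C8–O stereocentre and the C7–C11 bond.** Lactone 24 comes from keto ester 22 by reduction, with hydride arriving on the α face because the β face of C8 is screened by the C10 methyl. Keto ester 22 is cut at C7–C11 into ketone 19 and methyl bromoacetate 20. This bond is chosen because the C8 carbonyl makes C7 nucleophilic, and C7 (not the neopentyl C9) is the position that enolises. The forward reaction must place the side chain equatorial, which equilibration through the enolate achieves.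

**Telling the two carbonyls apart; the C3 stereocentre.** Ketone 19 is traced through 18, 17 and 16 to enedione 15. The saturated C8 ketone is masked as a dioxolane, the C3 enone is reduced in 1,2-fashion under the control of the ring conformation fixed by C10, and the new alcohol is silylated before C8 is released.

**C1–C2 saturation.** Enedione 15 is traced to dienedione 14. Adding the C1=C2 alkene in the retrosynthetic sense makes ring A a cross-conjugated cyclohexadienone, the direct product of a phenol dearomatisation. The forward step must reduce the disubstituted alkene and leave the tetrasubstituted one.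

**C9–C10 bond (key disconnection).** Dienedione 14 is cut between C9 and C10 to the achiral phenolic diazoketone 13. This one cut removes ring B and the only stereocentre, and leaves an aromatic ring that can be bought almost complete. The forward step must form the quaternary centre para to the hydroxyl, on one enantiotopic face of the arene, under a chiral dirhodium tetracarboxylate.

**C8–C9 bond.** Diazoketone 13 is traced through its acetate 12 and acid chloride 11 to acid 9 and the one-carbon unit (trimethylsilyl)diazomethane 10. The phenol is held as an acetate only while the acyl chloride exists.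

**Arene oxygen and the C6=C7 bond.** Acid 9 goes back through hydroxy acid 8 to boronate 6, to its unsaturated precursor 5 and to bromide 4; the C–O bond comes from C–B and that from C–Br. Cutting the alkene of 4 gives aldehyde 2 and triethyl phosphonoacetate 3. Bromide 2 comes from 2,6-dimethylbenzaldehyde 1, in which both methyls and the formyl group direct an electrophile to C3.

## Alternatives that were turned down

**Alternative 1:** Biomimetic transannular cyclisation. The C5–C10 bond is cut to give the ten-membered (E,E)-germacradienolide A1. In the forward sense a Brønsted acid protonates C1=C10, the C10 cation is captured across the ring by C5, and loss of H5 gives the eudesmanolide A2. In its favour, both rings form in one step with C10 set relative to C7 through a chair-like folding, and A2 is simply the free alcohol of silyl ether 27, so the end game would be shared. Against it, A1 is itself a hard target: a medium ring with two E-trisubstituted alkenes and three stereocentres. The cyclisation is also hard to steer. The C4 cation can lose a proton towards C3, C15 or C5, and loss towards the carbinol C3 gives an enol and hence a 3-ketone. The allylic 3-hydroxyl of A1 can ionise under the same acid. On ring construction this alternative is stronger, but it moves the difficulty into the precursor. The chosen route starts from an achiral, easily made arene and sets the quaternary centre by a catalyst.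

**Alternative 2:** Nickel-catalysed intramolecular [4+2] cycloaddition. The C3–C4 and C5–C10 bonds are cut to give the acyclic dienyne A3. In the forward sense a zerovalent nickel catalyst with a phosphite ligand joins the tethered alkyne and diene to give the bicyclic 1,4-diene A4. In its favour, two bonds, two rings and the quaternary centre form at once under neutral conditions, which is more bond formation per step than the chosen key step offers. Against it, A4 has no oxygen at C3, so a doubly allylic oxidation must follow, and C6 competes for it. The diene terminus that becomes C10 is fully substituted, which slows the cycloaddition. The C10 configuration would be relayed from the C8 silyloxy centre of A3, which has the wrong (α) orientation and must later be oxidised away; it is a sacrificial stereocentre, and A3 must first be made enantiopure over several steps. The chosen route gives up the double ring closure but delivers O3 and O8 at the right carbons directly, and takes its absolute configuration from a catalyst.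

**Alternative 3:** Vinylogous allylic alkylation closing ring B. The C6–C7 bond is cut to give the allylic carbonate A5. In the forward sense a nucleophilic tertiary amine displaces the carbonate in SN2′ fashion, the released alkoxide generates the extended enolate of the enone, and its γ carbon C6 attacks C7 in a second SN2′ step to give the keto acrylate A6. In its favour, A6 already carries the acrylate and the C8 acetate and is two steps (1,2-reduction, isobutyrylation) from the target. That avoids the lactone opening of the chosen route and is clearly the better end game. Against it, A5 must already contain the quaternary C10 and the C8 stereocentre, so the hardest problem is solved elsewhere. The enone can also be deprotonated at C2 rather than at the C6 methyl, and the extended enolate can react at C4. The C7 configuration relative to C8 rests on an untested transition state, and the acetate next to the reacting carbon is exposed to alkoxide. The chosen route is longer after ring closure, but it solves the quaternary centre in the ring-forming step and relays the other three centres by well-understood decalone chemistry.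

Key step: step 9

Assumption: one enantiomer of Rh2(PTTL)4 is taken to deliver the (10S)-dienedione 14; it is chosen by trial from the two mirror-image catalysts.

## Route

Step 1
Reactants: 1 2,6-dimethylbenzaldehyde
Product: 2 3-bromo-2,6-dimethylbenzaldehyde
Conditions: N-bromosuccinimide (1.05 equiv), conc. H2SO4, 0 °C to rt
Reagents that add atoms: N-bromosuccinimide, O=C1CCC(=O)N1Br
Why: Electrophilic aromatic bromination; C3 is ortho to one methyl, para to the other and meta to the protonated formyl group, so all three substituents direct to it, whereas C4 is para to the formyl group; the ionic medium spares the benzylic C–H bonds.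

Step 2
Reactants: 2 3-bromo-2,6-dimethylbenzaldehyde; 3 triethyl phosphonoacetate
Product: 4 ethyl (E)-3-(3-bromo-2,6-dimethylphenyl)prop-2-enoate
Conditions: NaH, THF, 0 °C to rt
Reagents that add atoms: none
Why: Horner–Wadsworth–Emmons olefination; the small stabilised phosphonate anion adds even to a 2,6-disubstituted benzaldehyde and gives the E-alkene, whose geometry is of no consequence later.

Step 3
Reactants: 4 ethyl (E)-3-(3-bromo-2,6-dimethylphenyl)prop-2-enoate
Product: 5 ethyl (E)-3-[2,6-dimethyl-3-(4,4,5,5-tetramethyl-1,3,2-dioxaborolan-2-yl)phenyl]prop-2-enoate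
Conditions: bis(pinacolato)diboron, PdCl2(dppf) (3 mol %), KOAc, 1,4-dioxane, 90 °C
Reagents that add atoms: bis(pinacolato)diboron, CC1(C)OB(OC1(C)C)B1OC(C)(C)C(C)(C)O1
Why: Miyaura borylation (oxidative addition of zerovalent palladium into C–Br, then transmetalation with the acetate-activated diboron); it is placed before the hydrogenation so that no C–Br bond is ever exposed to H2 over palladium.

Step 4
Reactants: 5 ethyl (E)-3-[2,6-dimethyl-3-(4,4,5,5-tetramethyl-1,3,2-dioxaborolan-2-yl)phenyl]prop-2-enoate
Product: 6 ethyl 3-[2,6-dimethyl-3-(4,4,5,5-tetramethyl-1,3,2-dioxaborolan-2-yl)phenyl]propanoate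
Conditions: H2 (1 atm), 10% Pd/C, EtOAc, rt
Reagents that add atoms: none
Why: Heterogeneous hydrogenation of a cinnamate C=C bond; the aryl boronate, the ester and the arene are inert under these conditions.

Step 5
Reactants: 6 ethyl 3-[2,6-dimethyl-3-(4,4,5,5-tetramethyl-1,3,2-dioxaborolan-2-yl)phenyl]propanoate
Product: 8 3-(3-hydroxy-2,6-dimethylphenyl)propanoic acid, via ethyl 3-(3-hydroxy-2,6-dimethylphenyl)propanoate 7 (not isolated)
Conditions: 30% H2O2 (2 equiv), 2 M NaOH, THF, 0 °C; then 50 °C; HCl to pH 2
Reagents that add atoms: hydrogen peroxide, OO; sodium hydroxide, [Na+].[OH-]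
Why: Alkaline peroxide oxidation of the aryl boronate (1,2-shift of the aryl group from boron to oxygen at the same ring carbon), followed in the same basic medium by saponification of the ethyl ester.

Step 6
Reactants: 8 3-(3-hydroxy-2,6-dimethylphenyl)propanoic acid
Product: 9 3-(3-acetoxy-2,6-dimethylphenyl)propanoic acid
Conditions: Ac2O (1.5 equiv), 2 M NaOH, 0 °C, 15 min; HCl to pH 2
Reagents that add atoms: acetic anhydride, CC(=O)OC(C)=O
Why: Chattaway-type acetylation of the phenoxide in cold aqueous base, where any mixed anhydride at the carboxylate is hydrolysed; the acetate stops the phenol from being acylated in the acid chloride step.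

Step 7
Reactants: 9 3-(3-acetoxy-2,6-dimethylphenyl)propanoic acid; 10 (trimethylsilyl)diazomethane
Product: 12 3-(4-diazo-3-oxobutyl)-2,4-dimethylphenyl acetate, via 3-(3-acetoxy-2,6-dimethylphenyl)propanoyl chloride 11 (not isolated)
Conditions: (COCl)2, DMF (cat.), CH2Cl2, 0 °C to rt; concentrate; 10 (2.2 equiv), THF–MeCN (1:1), 0 °C to rt
Reagents that add atoms: none
Why: Acid chloride formation followed by C-acylation of the diazoalkane with loss of the silyl group (the diazoketone stage of an Arndt–Eistert sequence); the excess of 10 consumes residual HCl so that no chloromethyl ketone forms, and the aryl acetate is inert.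

Step 8
Reactants: 12 3-(4-diazo-3-oxobutyl)-2,4-dimethylphenyl acetate
Product: 13 1-diazo-4-(3-hydroxy-2,6-dimethylphenyl)butan-2-one
Conditions: K2CO3 (1.2 equiv), MeOH, 0 °C, 30 min; pH 7 buffer
Reagents that add atoms: none
Why: Methanolysis of an aryl acetate is fast at 0 °C because phenoxide is a good leaving group, and α-diazoketones tolerate mild base; a neutral work-up avoids acid-induced loss of N2.

Step 9
Reactants: 13 1-diazo-4-(3-hydroxy-2,6-dimethylphenyl)butan-2-one
Product: 14 (8aS)-5,8a-dimethyl-1,3,4,8a-tetrahydronaphthalene-2,6-dione [(10S)-11,12,13-trinoreudesma-1,4-diene-3,8-dione]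
Conditions: Rh2(PTTL)4 [dirhodium tetrakis(N-phthaloyl-tert-leucinate), divalent rhodium] (1 mol %) of the chiral sense that gives (10S)-14, CH2Cl2, 0 °C, 13 added over 4 h (final 0.01 M)
Reagents that add atoms: none
Why: Proposed new method: loss of N2 at the dirhodium centre gives an electrophilic α-keto carbenoid at C9, held by the tether C6–C7–C8 over the C5–C10 edge of the arene; the carbon C10, para to the hydroxyl, attacks it (directly, or by cyclopropanation of C5=C10 followed by cleavage of the C5–C9 bond under the push of the enolic oxygen through C4), which forms C9–C10, and transfer of the phenolic proton to C9 leaves the cross-conjugated dienone. The closest known reaction types are the acid- or dirhodium-promoted cyclisation of phenolic diazoketones to fused cyclohexa-2,5-dienones, which is racemic, and the catalytic asymmetric dearomatisation of phenols and naphthols by metal carbenes; new here is their combination in an enantioselective ring closure with an acceptor-only carbenoid. Ring B closes as a six-membered carbocycle in which both carbons of the attacked arene bond, C5 and C10, become ring members (6-endo mode), the natural mode for a tether of this length. The new stereocentre C10 arises because the two faces of the achiral arene are enantiotopic, and the face is chosen by the wall of N-phthaloyl groups of the tert-leucinate ligands around the carbenoid, that is, by the catalyst alone. The step needs para attack at C10 over ortho attack at C4: C10 is the more nucleophilic position and has only C1–H beside it, whereas C4 is wedged between the oxygen-bearing C3 and the tether-bearing C5. It also needs C–C bond formation to outrun O–H insertion, which can only be intermolecular here and is suppressed by slow addition at high dilution, and to outrun ring expansion of a norcaradiene, which the irreversible enol-driven cyclopropane opening should prevent. The methyl group on C10 excludes rearomatisation, so the quaternary centre persists, and no C–H insertion site lies within reach of C9.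

Step 10
Reactants: 14 (8aS)-5,8a-dimethyl-1,3,4,8a-tetrahydronaphthalene-2,6-dione
Product: 15 (8aR)-5,8a-dimethyl-1,3,4,7,8,8a-hexahydronaphthalene-2,6-dione [(10R)-11,12,13-trinoreudesm-4-ene-3,8-dione]
Conditions: H2 (1 atm), RhCl(PPh3)3 (5 mol %), benzene–EtOH (1:1), rt
Reagents that add atoms: none
Why: Homogeneous hydrogenation with RhCl(PPh3)3 selects by substitution: the disubstituted C1=C2 bond of a cross-conjugated 1,4-dien-3-one is reduced, while the tetrasubstituted C4=C5 bond and both ketones remain; C10 is untouched, and its descriptor changes from S to R only because C9 now outranks the saturated C1.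

Step 11
Reactants: 15 (8aR)-5,8a-dimethyl-1,3,4,7,8,8a-hexahydronaphthalene-2,6-dione
Product: 16 (10R)-8,8-(ethylenedioxy)-11,12,13-trinoreudesm-4-en-3-one
Conditions: HOCH2CH2OH (3 equiv), pyridinium p-toluenesulfonate (10 mol %), benzene, reflux, Dean–Stark
Reagents that add atoms: ethylene glycol, OCCO
Why: Acid-catalysed dioxolane formation is much faster at the saturated C8 ketone than at the conjugated, α-methylated C3 enone, so the reaction can be stopped at the monoketal.

Step 12
Reactants: 16 (10R)-8,8-(ethylenedioxy)-11,12,13-trinoreudesm-4-en-3-one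
Product: 17 (3S,10R)-8,8-(ethylenedioxy)-11,12,13-trinoreudesm-4-en-3β-ol
Conditions: NaBH4, CeCl3·7H2O, MeOH, −40 °C
Reagents that add atoms: none
Why: Luche 1,2-reduction; hydride adds to C3 along the axial trajectory on the α face and, through a chair-like transition state, gives the quasi-equatorial 3β-alcohol, as in 4-en-3-ones of the steroid series, while the ketal keeps C8 out of the reaction.

Step 13
Reactants: 17 (3S,10R)-8,8-(ethylenedioxy)-11,12,13-trinoreudesm-4-en-3β-ol
Product: 18 (3S,10R)-3β-(tert-butyldimethylsilyloxy)-8,8-(ethylenedioxy)-11,12,13-trinoreudesm-4-ene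
Conditions: TBSCl, imidazole, DMF, rt
Reagents that add atoms: tert-butyldimethylsilyl chloride, CC(C)(C)[Si](C)(C)Cl
Why: Standard imidazole-promoted silylation of a secondary alcohol; the silyl ether will survive amide bases, hydride and aqueous hydroxide and marks O3 for the later isobutyrate.

Step 14
Reactants: 18 (3S,10R)-3β-(tert-butyldimethylsilyloxy)-8,8-(ethylenedioxy)-11,12,13-trinoreudesm-4-ene
Product: 19 (3S,10R)-3β-(tert-butyldimethylsilyloxy)-11,12,13-trinoreudesm-4-en-8-one
Conditions: pyridinium p-toluenesulfonate (20 mol %), acetone–H2O (9:1), 50 °C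
Reagents that add atoms: water, O
Why: Mild acid hydrolysis of the dioxolane; a secondary TBS ether withstands pyridinium p-toluenesulfonate, and the weak acid should not ionise the allylic C3–O bond.

Step 15
Reactants: 19 (3S,10R)-3β-(tert-butyldimethylsilyloxy)-11,12,13-trinoreudesm-4-en-8-one; 20 methyl bromoacetate
Product: 22 methyl (3S,7R,10R)-3β-(tert-butyldimethylsilyloxy)-8-oxo-13-noreudesm-4-en-12-oate, via methyl 3β-(tert-butyldimethylsilyloxy)-8-oxo-13-nor-7-epi-eudesm-4-en-12-oate 21 (not isolated)
Conditions: LiN(iPr)2 (1.05 equiv), THF, −78 °C; 20, DMPU, −78 to −20 °C; then NaOMe (0.2 equiv), MeOH, 0 °C to rt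
Reagents that add atoms: none
Why: Kinetic enolate alkylation; the amide base removes the less hindered C7–H rather than the neopentyl C9–H, and SN2 attack on 20 forms C7–C11. Axial attack is expected to favour the 7α-epimer 21 first, and methoxide equilibration through the enolate then places the side chain equatorial (7β), so C7 is set under thermodynamic control.

Step 16
Reactants: 22 methyl (3S,7R,10R)-3β-(tert-butyldimethylsilyloxy)-8-oxo-13-noreudesm-4-en-12-oate
Product: 24 (3S,7R,8R,10R)-3β-(tert-butyldimethylsilyloxy)-13-noreudesm-4-en-12,8β-olide, via methyl 8β-hydroxy-3β-(tert-butyldimethylsilyloxy)-13-noreudesm-4-en-12-oate 23 (not isolated)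
Conditions: LiBH(sBu)3, THF, −78 to 0 °C; aq NH4Cl; then pyridinium p-toluenesulfonate (cat.), benzene, 60 °C
Reagents that add atoms: none
Why: The bulky hydride attacks C8 along the equatorial direction on the α face, since the axial β approach is blocked by the 1,3-diaxial C10 methyl; this gives the axial 8β-oxygen cis to the equatorial C7 side chain, which then closes the cis-fused γ-lactone by acyl substitution.

Step 17
Reactants: 24 (3S,7R,8R,10R)-3β-(tert-butyldimethylsilyloxy)-13-noreudesm-4-en-12,8β-olide
Product: 25 13-(dimethylamino)-3β-(tert-butyldimethylsilyloxy)eudesm-4-en-12,8β-olide (mixture of C11 epimers)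
Conditions: LiN(iPr)2, THF, −78 °C; CH2=NMe2+ I−, −78 °C to rt
Reagents that add atoms: N,N-dimethylmethyleneiminium iodide, C=[N+](C)C.[I-]
Why: Mannich reaction of the lactone enolate (C11 is the only acidic position) with a preformed iminium salt; the C11 configuration is irrelevant because the centre becomes sp2 in the next step.

Step 18
Reactants: 25 13-(dimethylamino)-3β-(tert-butyldimethylsilyloxy)eudesm-4-en-12,8β-olide
Product: 27 (3S,7R,8R,10R)-3β-(tert-butyldimethylsilyloxy)eudesma-4,11(13)-dien-12,8β-olide, via 13-(trimethylammonio)-3β-(tert-butyldimethylsilyloxy)eudesm-4-en-12,8β-olide iodide 26 (not isolated)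
Conditions: MeI (excess), THF, rt; then NaHCO3 (aq), EtOAc, rt
Reagents that add atoms: none
Why: Quaternisation followed by E1cB loss of trimethylamine gives the exocyclic methylene; bicarbonate in a two-phase system without an alcohol avoids conjugate addition to the new Michael acceptor.

Step 19
Reactants: 27 (3S,7R,8R,10R)-3β-(tert-butyldimethylsilyloxy)eudesma-4,11(13)-dien-12,8β-olide
Product: 29 methyl (3S,7R,8R,10R)-8β-hydroxy-3β-(tert-butyldimethylsilyloxy)eudesma-4,11(13)-dien-12-oate, via potassium 8β-hydroxy-3β-(tert-butyldimethylsilyloxy)eudesma-4,11(13)-dien-12-oate 28 (not isolated)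
Conditions: KOH (1.1 equiv), THF–H2O (3:1), 0 °C to rt; CO2 to pH 8; evaporate; MeI (3 equiv), DMF, 0 °C; used at once
Reagents that add atoms: potassium hydroxide, [K+].[OH-]; iodomethane, CI
Why: Saponification opens the lactone irreversibly by acyl–oxygen cleavage, so C8 keeps its configuration and the carboxylate cannot relactonise; without an alcohol nucleophile, conjugate addition is minimised, and SN2 O-methylation of the carboxylate under near-neutral conditions gives the hydroxy ester. Methoxide in methanol is avoided because it would add to C13 and the γ-lactone equilibrium would return the ring.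

Step 20
Reactants: 29 methyl (3S,7R,8R,10R)-8β-hydroxy-3β-(tert-butyldimethylsilyloxy)eudesma-4,11(13)-dien-12-oate
Product: 30 methyl (3S,7R,8R,10R)-8β-acetoxy-3β-(tert-butyldimethylsilyloxy)eudesma-4,11(13)-dien-12-oate
Conditions: Ac2O, 4-(dimethylamino)pyridine, pyridine, 0 °C to rt
Reagents that add atoms: acetic anhydride, CC(=O)OC(C)=O
Why: Nucleophile-catalysed acylation of the axial 8β-hydroxyl, which has one 1,3-diaxial methyl and should react at a useful rate; it traps the hydroxyl before it can close back onto the ester.

Step 21
Reactants: 30 methyl (3S,7R,8R,10R)-8β-acetoxy-3β-(tert-butyldimethylsilyloxy)eudesma-4,11(13)-dien-12-oate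
Product: 31 methyl (3S,7R,8R,10R)-8β-acetoxy-3β-hydroxyeudesma-4,11(13)-dien-12-oate
Conditions: HF·pyridine, THF–pyridine, 0 °C to rt
Reagents that add atoms: none
Why: Fluoride-driven Si–O cleavage under buffered conditions; both esters and the acrylate are inert and no C–O bond is broken, so C3 keeps its configuration.

Step 22
Reactants: 31 methyl (3S,7R,8R,10R)-8β-acetoxy-3β-hydroxyeudesma-4,11(13)-dien-12-oate
Product: 32 methyl (3S,7R,8R,10R)-8β-acetoxy-3β-(isobutyryloxy)eudesma-4,11(13)-dien-12-oate (CNP0127901.1)
Conditions: (iPrCO)2O, 4-(dimethylamino)pyridine (cat.), Et3N, CH2Cl2, rt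
Reagents that add atoms: isobutyric anhydride, CC(C)C(=O)OC(=O)C(C)C
Why: Nucleophile-catalysed acylation of the allylic 3β-alcohol with retention of configuration, since only the O–H bond reacts.

## Compound list

1 | 2,6-dimethylbenzaldehyde | Cc1cccc(C)c1C=O | starting material
2 | 3-bromo-2,6-dimethylbenzaldehyde | Cc1ccc(Br)c(C)c1C=O | intermediate
3 | triethyl phosphonoacetate | CCOC(=O)CP(=O)(OCC)OCC | starting material
4 | ethyl (E)-3-(3-bromo-2,6-dimethylphenyl)prop-2-enoate | CCOC(=O)/C=C/c1c(C)ccc(Br)c1C | intermediate
5 | ethyl (E)-3-[2,6-dimethyl-3-(4,4,5,5-tetramethyl-1,3,2-dioxaborolan-2-yl)phenyl]prop-2-enoate | CCOC(=O)/C=C/c1c(C)ccc(B2OC(C)(C)C(C)(C)O2)c1C | intermediate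
6 | ethyl 3-[2,6-dimethyl-3-(4,4,5,5-tetramethyl-1,3,2-dioxaborolan-2-yl)phenyl]propanoate | CCOC(=O)CCc1c(C)ccc(B2OC(C)(C)C(C)(C)O2)c1C | intermediate
7 | ethyl 3-(3-hydroxy-2,6-dimethylphenyl)propanoate | CCOC(=O)CCc1c(C)ccc(O)c1C | intermediate (not isolated)
8 | 3-(3-hydroxy-2,6-dimethylphenyl)propanoic acid | OC(=O)CCc1c(C)ccc(O)c1C | intermediate
9 | 3-(3-acetoxy-2,6-dimethylphenyl)propanoic acid | CC(=O)Oc1ccc(C)c(CCC(O)=O)c1C | intermediate
10 | (trimethylsilyl)diazomethane | C[Si](C)(C)C=[N+]=[N-] | starting material
11 | 3-(3-acetoxy-2,6-dimethylphenyl)propanoyl chloride | CC(=O)Oc1ccc(C)c(CCC(Cl)=O)c1C | intermediate (not isolated)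
12 | 3-(4-diazo-3-oxobutyl)-2,4-dimethylphenyl acetate | CC(=O)Oc1ccc(C)c(CCC(=O)C=[N+]=[N-])c1C | intermediate
13 | 1-diazo-4-(3-hydroxy-2,6-dimethylphenyl)butan-2-one | Cc1ccc(O)c(C)c1CCC(=O)C=[N+]=[N-] | intermediate
14 | (8aS)-5,8a-dimethyl-1,3,4,8a-tetrahydronaphthalene-2,6-dione [(10S)-11,12,13-trinoreudesma-1,4-diene-3,8-dione] | O=C1CCC2=C(C)C(=O)C=C[C@]2(C)C1 | intermediate
15 | (8aR)-5,8a-dimethyl-1,3,4,7,8,8a-hexahydronaphthalene-2,6-dione [(10R)-11,12,13-trinoreudesm-4-ene-3,8-dione] | O=C1CCC2=C(C)C(=O)CC[C@]2(C)C1 | intermediate
16 | (10R)-8,8-(ethylenedioxy)-11,12,13-trinoreudesm-4-en-3-one | O1CCOC12CCC3=C(C)C(=O)CC[C@]3(C)C2 | intermediate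
17 | (3S,10R)-8,8-(ethylenedioxy)-11,12,13-trinoreudesm-4-en-3β-ol | O1CCOC12CCC3=C(C)[C@@H](O)CC[C@]3(C)C2 | intermediate
18 | (3S,10R)-3β-(tert-butyldimethylsilyloxy)-8,8-(ethylenedioxy)-11,12,13-trinoreudesm-4-ene | O1CCOC12CCC3=C(C)[C@@H](O[Si](C)(C)C(C)(C)C)CC[C@]3(C)C2 | intermediate
19 | (3S,10R)-3β-(tert-butyldimethylsilyloxy)-11,12,13-trinoreudesm-4-en-8-one | O=C1CCC2=C(C)[C@@H](O[Si](C)(C)C(C)(C)C)CC[C@]2(C)C1 | intermediate
20 | methyl bromoacetate | COC(=O)CBr | starting material
21 | methyl 3β-(tert-butyldimethylsilyloxy)-8-oxo-13-nor-7-epi-eudesm-4-en-12-oate (7α side chain) | COC(=O)C[C@@H]1CC2=C(C)[C@@H](O[Si](C)(C)C(C)(C)C)CC[C@]2(C)CC1=O | intermediate (not isolated)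
22 | methyl (3S,7R,10R)-3β-(tert-butyldimethylsilyloxy)-8-oxo-13-noreudesm-4-en-12-oate (7β side chain) | COC(=O)C[C@H]1CC2=C(C)[C@@H](O[Si](C)(C)C(C)(C)C)CC[C@]2(C)CC1=O | intermediate
23 | methyl 8β-hydroxy-3β-(tert-butyldimethylsilyloxy)-13-noreudesm-4-en-12-oate | COC(=O)C[C@H]1CC2=C(C)[C@@H](O[Si](C)(C)C(C)(C)C)CC[C@]2(C)C[C@H]1O | intermediate (not isolated)
24 | (3S,7R,8R,10R)-3β-(tert-butyldimethylsilyloxy)-13-noreudesm-4-en-12,8β-olide (cis-fused lactone) | O=C1C[C@H]2CC3=C(C)[C@@H](O[Si](C)(C)C(C)(C)C)CC[C@]3(C)C[C@H]2O1 | intermediate
25 | 13-(dimethylamino)-3β-(tert-butyldimethylsilyloxy)eudesm-4-en-12,8β-olide (C11 epimers) | O=C1C(CN(C)C)[C@H]2CC3=C(C)[C@@H](O[Si](C)(C)C(C)(C)C)CC[C@]3(C)C[C@H]2O1 | intermediate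
26 | 13-(trimethylammonio)-3β-(tert-butyldimethylsilyloxy)eudesm-4-en-12,8β-olide iodide | O=C1C(C[N+](C)(C)C)[C@H]2CC3=C(C)[C@@H](O[Si](C)(C)C(C)(C)C)CC[C@]3(C)C[C@H]2O1.[I-] | intermediate (not isolated)
27 | (3S,7R,8R,10R)-3β-(tert-butyldimethylsilyloxy)eudesma-4,11(13)-dien-12,8β-olide | C=C1[C@H]2CC3=C(C)[C@@H](O[Si](C)(C)C(C)(C)C)CC[C@]3(C)C[C@H]2OC1=O | intermediate
28 | potassium 8β-hydroxy-3β-(tert-butyldimethylsilyloxy)eudesma-4,11(13)-dien-12-oate | C=C(C(=O)[O-])[C@H]1CC2=C(C)[C@@H](O[Si](C)(C)C(C)(C)C)CC[C@]2(C)C[C@H]1O.[K+] | intermediate (not isolated)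
29 | methyl (3S,7R,8R,10R)-8β-hydroxy-3β-(tert-butyldimethylsilyloxy)eudesma-4,11(13)-dien-12-oate | C=C(C(=O)OC)[C@H]1CC2=C(C)[C@@H](O[Si](C)(C)C(C)(C)C)CC[C@]2(C)C[C@H]1O | intermediate
30 | methyl (3S,7R,8R,10R)-8β-acetoxy-3β-(tert-butyldimethylsilyloxy)eudesma-4,11(13)-dien-12-oate | C=C(C(=O)OC)[C@H]1CC2=C(C)[C@@H](O[Si](C)(C)C(C)(C)C)CC[C@]2(C)C[C@H]1OC(C)=O | intermediate
31 | methyl (3S,7R,8R,10R)-8β-acetoxy-3β-hydroxyeudesma-4,11(13)-dien-12-oate | C=C(C(=O)OC)[C@H]1CC2=C(C)[C@@H](O)CC[C@]2(C)C[C@H]1OC(C)=O | intermediate
32 | methyl (3S,7R,8R,10R)-8β-acetoxy-3β-(isobutyryloxy)eudesma-4,11(13)-dien-12-oate (CNP0127901.1) | C=C(C(=O)OC)[C@H]1CC2=C(C)[C@@H](OC(=O)C(C)C)CC[C@]2(C)C[C@H]1OC(C)=O | target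

## Step count and least certain steps

Total: 22 steps. Longest linear sequence: 22 steps (the route is fully linear; 3, 10 and 20 are bought).

**Step 9 (key step, proposed new method).** The most likely failure is poor facial discrimination, because an acceptor-only carbenoid reacts through an early, loosely organised transition state. Further risks are attack at the ortho carbon C4, ring expansion of a norcaradiene to a cycloheptatriene, and intermolecular O–H insertion. Fallback by known chemistry: setting out from 13, treatment with CF3CO2H in CH2Cl2 at −20 °C (protonation to the diazonium ion and displacement by the para carbon, the established racemic cyclisation of phenolic diazoketones) should give the racemic dienedione F1. Preparative chromatography on a chiral stationary phase then separates 14 from its (8aR)-enantiomer F2, which is set aside. The route is rejoined at 14.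

**Step 19.** The hydroxy ester may close back to the lactone during methylation or before acetylation, and hydroxide may add to C13 in competition with lactone opening. Fallback that never forms the lactone, setting out from 19:
- Alkylation with allyl bromide (LiN(iPr)2, THF, −78 °C; then NaOMe equilibration) should give the 7β-allyl ketone F3.
- LiBH(sBu)3 should give the 8β-alcohol F4, and Ac2O with 4-(dimethylamino)pyridine the acetate F5.
- OsO4 (cat.) with N-methylmorpholine N-oxide should dihydroxylate only the monosubstituted alkene, the tetrasubstituted C4=C5 bond being too hindered, to give the diol F6.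
- NaIO4 should cleave F6 to the aldehyde F7.
- α-Methylenation with aqueous formaldehyde and pyrrolidinium propionate should give the enal F8.
- Pinnick oxidation (NaClO2, NaH2PO4, 2-methylbut-2-ene) should give the acrylic acid F9.
- MeI with K2CO3 in DMF should return the route at 30.

**Step 15.** Risks are incomplete regiocontrol (C9 against C7), dialkylation, and a modest thermodynamic preference for the equatorial C7 epimer, since the sp2 centre C5 removes one 1,3-diaxial contact. Fallback, setting out from 19: condensation with pyrrolidine (4 Å molecular sieves, benzene, reflux) should give the less hindered enamine F10. Stork alkylation with 20 in MeCN and hydrolysis with buffered aqueous acetic acid gives monoalkylation only and should return the route at 22 after the same equilibration.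

**Step 12.** Hydride delivery may show poor facial selectivity, since the C4 methyl adds A(1,2) strain to the quasi-equatorial alcohol. Fallback, setting out from 16: if the 3α-alcohol F11 is formed in quantity, it is separated and inverted by a Mitsunobu reaction (PPh3, diisopropyl azodicarboxylate, 4-nitrobenzoic acid) to the 3β-(4-nitrobenzoate) F12. SN2′ attack is disfavoured because it would have to occur at the fully substituted C5. Methanolysis of F12 (K2CO3, MeOH) should return the route at 17.

## Further compounds

F1 | step 9 | racemic 5,8a-dimethyl-1,3,4,8a-tetrahydronaphthalene-2,6-dione | O=C1CCC2=C(C)C(=O)C=CC2(C)C1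
F2 | step 9 | (8aR)-5,8a-dimethyl-1,3,4,8a-tetrahydronaphthalene-2,6-dione | O=C1CCC2=C(C)C(=O)C=C[C@@]2(C)C1
F3 | step 19 | 7β-allyl-3β-(tert-butyldimethylsilyloxy)-11,12,13-trinoreudesm-4-en-8-one | C=CC[C@H]1CC2=C(C)[C@@H](O[Si](C)(C)C(C)(C)C)CC[C@]2(C)CC1=O
F4 | step 19 | 7β-allyl-3β-(tert-butyldimethylsilyloxy)-11,12,13-trinoreudesm-4-en-8β-ol | C=CC[C@H]1CC2=C(C)[C@@H](O[Si](C)(C)C(C)(C)C)CC[C@]2(C)C[C@H]1O
F5 | step 19 | 7β-allyl-3β-(tert-butyldimethylsilyloxy)-11,12,13-trinoreudesm-4-en-8β-yl acetate | C=CC[C@H]1CC2=C(C)[C@@H](O[Si](C)(C)C(C)(C)C)CC[C@]2(C)C[C@H]1OC(C)=O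
F6 | step 19 | 7β-(2,3-dihydroxypropyl)-3β-(tert-butyldimethylsilyloxy)-11,12,13-trinoreudesm-4-en-8β-yl acetate (carbinol epimers) | OCC(O)C[C@H]1CC2=C(C)[C@@H](O[Si](C)(C)C(C)(C)C)CC[C@]2(C)C[C@H]1OC(C)=O
F7 | step 19 | 8β-acetoxy-3β-(tert-butyldimethylsilyloxy)-13-noreudesm-4-en-12-al | O=CC[C@H]1CC2=C(C)[C@@H](O[Si](C)(C)C(C)(C)C)CC[C@]2(C)C[C@H]1OC(C)=O
F8 | step 19 | 8β-acetoxy-3β-(tert-butyldimethylsilyloxy)eudesma-4,11(13)-dien-12-al | C=C(C=O)[C@H]1CC2=C(C)[C@@H](O[Si](C)(C)C(C)(C)C)CC[C@]2(C)C[C@H]1OC(C)=O
F9 | step 19 | 8β-acetoxy-3β-(tert-butyldimethylsilyloxy)eudesma-4,11(13)-dien-12-oic acid | C=C(C(=O)O)[C@H]1CC2=C(C)[C@@H](O[Si](C)(C)C(C)(C)C)CC[C@]2(C)C[C@H]1OC(C)=O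
F10 | step 15 | 1-[3β-(tert-butyldimethylsilyloxy)-11,12,13-trinoreudesma-4,7-dien-8-yl]pyrrolidine | C1CCN(C1)C1=CCC2=C(C)[C@@H](O[Si](C)(C)C(C)(C)C)CC[C@]2(C)C1
F11 | step 12 | (3R,10R)-8,8-(ethylenedioxy)-11,12,13-trinoreudesm-4-en-3α-ol | O1CCOC12CCC3=C(C)[C@H](O)CC[C@]3(C)C2
F12 | step 12 | (3S,10R)-8,8-(ethylenedioxy)-11,12,13-trinoreudesm-4-en-3β-yl 4-nitrobenzoate | O1CCOC12CCC3=C(C)[C@@H](OC(=O)c4ccc(cc4)[N+](=O)[O-])CC[C@]3(C)C2
A1 | alternative 1 | 3β-hydroxygermacra-1(10)E,4E,11(13)-trien-12,8β-olide | C=C1[C@H]2C/C=C(\C)[C@@H](O)C/C=C(\C)C[C@H]2OC1=O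
A2 | alternative 1 | 3β-hydroxyeudesma-4,11(13)-dien-12,8β-olide | C=C1[C@H]2CC3=C(C)[C@@H](O)CC[C@]3(C)C[C@H]2OC1=O
A3 | alternative 2 | (3E,6R)-6-(tert-butyldimethylsilyloxy)-4-methylundeca-1,3-dien-9-yne | CC#CCC[C@@H](O[Si](C)(C)C(C)(C)C)C/C(C)=C/C=C
A4 | alternative 2 | 8α-(tert-butyldimethylsilyloxy)-11,12,13-trinoreudesma-1,4-diene | CC(C)(C)[Si](C)(C)O[C@@H]1CCC2=C(C)CC=C[C@]2(C)C1
A5 | alternative 3 | methyl 8β-acetoxy-7-(tert-butoxycarbonyloxy)-3-oxo-6,7-secoeudesma-4,11(13)-dien-12-oate (C7 epimers) | C=C(C(=O)OC)C(OC(=O)OC(C)(C)C)[C@H](OC(C)=O)C[C@@]1(C)CCC(=O)C(C)=C1C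
A6 | alternative 3 | methyl 8β-acetoxy-3-oxoeudesma-4,11(13)-dien-12-oate | C=C(C(=O)OC)[C@H]1CC2=C(C)C(=O)CC[C@]2(C)C[C@H]1OC(C)=O
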